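In the end group, the cyclohexane ring (C1–C6, carotenoid numbering) and the 2,5-dihydrofuran ring (O, C5, C6, C7, C8) share the bond C5–C6, so that O–C8–C7 is a three-atom bridge from C5 to C6. The route exploits this: an acyclic 2-silyloxy-4-alkoxy-1,3-diene (C2=C3–C4=C5), whose ether oxygen carries an enantiopure 1,1-dimethylallenyl carbinol (C8), undergoes an intramolecular Diels–Alder reaction with the distal allene bond C6=C1. One operation forms C1–C2 and C5–C6, closes both rings, creates the gem-dimethyl carbon and sets C5 from C8. The precursor is a vinylogous ester of acetylacetone; the pentaene is attached last by Wittig reaction with a C10 dialdehyde.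

Key step: step 5

Remark on numbering: C1 = CMe2, C2 = ring CH2 next to it, C3 = CHOH, C4 = CH2, C5 = C(CH3)–O, C6 = ring-fusion alkene carbon, C7 = ring =CH, C8 = O–CH, C9–C12′ = polyene chain.

Remark on step 2: the (R,R) ligand is assumed to deliver the (4S)-carbinol 5; if the facial sense on this enal is the opposite, the (S,S) ligand is used with no other change.

Step 1
Reactants: 1 (tert-butyldimethylsilyloxy)acetaldehyde; 2 2-(triphenyl-λ5-phosphanylidene)propanal
Product: 3 (2E)-4-[(tert-butyldimethylsilyl)oxy]-2-methylbut-2-enal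
Conditions: toluene, 80 °C
Reagents that add atoms: none
Why: Wittig olefination with a formyl-stabilised ylide, which should give the E-trisubstituted enal (the later C9=C10 bond).

Step 2
Reactants: 3 (2E)-4-[(tert-butyldimethylsilyl)oxy]-2-methylbut-2-enal; 4 3-methoxy-3-methylbut-1-yne
Product: 5 (2E,4S)-1-[(tert-butyldimethylsilyl)oxy]-7-methoxy-3,7-dimethyloct-2-en-5-yn-4-ol
Conditions: Me2Zn (3 equiv), 4 (3 equiv), (R,R)-2,6-bis{[2-(hydroxydiphenylmethyl)pyrrolidin-1-yl]methyl}-4-methylphenol (10 mol%), Ph3PO (20 mol%), toluene, 0 °C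
Reagents that add atoms: none
Why: Catalytic enantioselective addition of an alkynylzinc to an enal (ProPhenol–dizinc alkynylation), in which the chiral dinuclear zinc catalyst sets the carbinol centre (later C8), the only source of absolute configuration in the route.

Step 3
Reactants: 5 (2E,4S)-1-[(tert-butyldimethylsilyl)oxy]-7-methoxy-3,7-dimethyloct-2-en-5-yn-4-ol
Product: 6 (2E,4R)-1-[(tert-butyldimethylsilyl)oxy]-3,7-dimethylocta-2,5,6-trien-4-ol
Conditions: LiAlH4 (2 equiv), THF, 0 °C to rt
Reagents that add atoms: none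
Why: Alkoxide-directed trans-hydroalumination of the propargylic alcohol followed by 1,2-elimination of the tertiary methoxide (formal SN2′ hydride reduction) gives the 1,1-dimethylallene without touching the carbinol centre, whose descriptor changes only by priority.

Step 4
Reactants: 6 (2E,4R)-1-[(tert-butyldimethylsilyl)oxy]-3,7-dimethylocta-2,5,6-trien-4-ol; 7 pent-3-yn-2-one
Product: 8 (3E)-4-({(2E,4R)-1-[(tert-butyldimethylsilyl)oxy]-3,7-dimethylocta-2,5,6-trien-4-yl}oxy)pent-3-en-2-one
Conditions: 7 (1.5 equiv), PMe3 (20 mol%), CH2Cl2, 0 °C to rt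
Reagents that add atoms: none
Why: Phosphine-catalysed oxa-Michael addition of the alcohol to the ynone should give the E vinylogous ester (alkoxy group anti to acetyl), the thermodynamically favoured isomer and the geometry that places the ether bridge on the outside of the later diene.

Step 5
Reactants: 8 (3E)-4-({(2E,4R)-1-[(tert-butyldimethylsilyl)oxy]-3,7-dimethylocta-2,5,6-trien-4-yl}oxy)pent-3-en-2-one
Product: 11 tert-butyl({(2E)-3-[(2R,7aR)-6-{[tert-butyl(dimethyl)silyl]oxy}-4,4,7a-trimethyl-2,4,5,7a-tetrahydro-1-benzofuran-2-yl]but-2-en-1-yl}oxy)dimethylsilane, via lithium dienolate 9 (not isolated), via silyl dienol ether 10 (not isolated)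
Conditions: LiN(i-Pr)2, THF, −78 °C; TBSCl, DMPU, −78 to 0 °C; solvent exchange to toluene (0.02 M), BHT, 80 °C
Reagents that add atoms: tert-butyldimethylsilyl chloride CC(C)(C)[Si](C)(C)Cl
Why: Kinetic deprotonation of the acetyl methyl group (C2) and O-silylation give the 2-silyloxy-4-alkoxy-1,3-diene 10, whose s-cis form adds across the distal allene bond C6=C1 in a concerted, asynchronous intramolecular Diels–Alder reaction in which C5–C6 is expected to form ahead of C1–C2. The closest known reaction type is the intramolecular allene Diels–Alder reaction of furfuryl allenyl ethers and of N-aryl allenecarboxamides, where a three-atom bridge from the diene terminus ends at the allene terminus and the distal allene bond reacts at moderate temperature. The cyclohexene ring (C1–C6) closes by the [4+2] cycloaddition itself, and the 2,5-dihydrofuran ring (O, C5, C6, C7, C8) closes as the bridge ring when C5–C6 forms, with C6=C7 left as its alkene. C5 is the only new stereocentre and is controlled by C8: in the folded transition state the forming dihydrofuran stands nearly at right angles to the diene plane, and the C8 side chain should take the side of C4–H in preference to the side of the inside methyl group on C5, which gives the side chain trans to that methyl group (5R from 8R), although this 1,3-induction may be modest. The step needs site selectivity (the proximal allene bond cannot react, as it would close a four-membered ring), regioselectivity (fixed by the bridge, with the nucleophilic CH2 terminus meeting the dimethyl-substituted carbon) and preference for cycloaddition over a [3,3] shift of the allyl vinyl ether unit, for which the strain released by the allene and the low temperature are relied on.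

Step 6
Reactants: 11 tert-butyl({(2E)-3-[(2R,7aR)-6-{[tert-butyl(dimethyl)silyl]oxy}-4,4,7a-trimethyl-2,4,5,7a-tetrahydro-1-benzofuran-2-yl]but-2-en-1-yl}oxy)dimethylsilane
Product: 12 (2R,7aR)-2-[(2E)-4-hydroxybut-2-en-2-yl]-4,4,7a-trimethyl-4,5,7,7a-tetrahydro-1-benzofuran-6(2H)-one
Conditions: Bu4NF, AcOH (1:1, 3 equiv), THF, 0 °C to rt
Reagents that add atoms: none
Why: Fluoride cleaves the silyl enol ether (C-protonation gives the C3 ketone) and the primary silyl ether, and the acetic acid buffer should suppress retro-oxa-Michael opening of the β-alkoxy ketone, which would scramble C5.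

Step 7
Reactants: 12 (2R,7aR)-2-[(2E)-4-hydroxybut-2-en-2-yl]-4,4,7a-trimethyl-4,5,7,7a-tetrahydro-1-benzofuran-6(2H)-one
Product: 13 (2R,6S,7aR)-2-[(2E)-4-hydroxybut-2-en-2-yl]-4,4,7a-trimethyl-2,4,5,6,7,7a-hexahydro-1-benzofuran-6-ol
Conditions: LiB(s-Bu)3H (2.5 equiv), THF, −78 °C; then NaOH, H2O2, 0 °C
Reagents that add atoms: none
Why: Diastereoselective ketone reduction with a bulky hydride, which should attack C3 from the equatorial direction, away from the two syn-axial methyl groups on C1 and C5, and so give the axial alcohol cis to the C5 methyl group (3S).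

Step 8
Reactants: 13 (2R,6S,7aR)-2-[(2E)-4-hydroxybut-2-en-2-yl]-4,4,7a-trimethyl-2,4,5,6,7,7a-hexahydro-1-benzofuran-6-ol
Product: 15 {(2E)-3-[(2R,6S,7aR)-6-hydroxy-4,4,7a-trimethyl-2,4,5,6,7,7a-hexahydro-1-benzofuran-2-yl]but-2-en-1-yl}triphenylphosphonium bromide, via allylic bromide 14 (not isolated)
Conditions: NBS, Me2S, CH2Cl2, −20 to 0 °C; then PPh3, rt
Reagents that add atoms: N-bromosuccinimide O=C1CCC(=O)N1Br; triphenylphosphine c1ccc(cc1)P(c1ccccc1)c1ccccc1
Why: Corey–Kim halogenation converts only the allylic alcohol into the bromide and leaves the hindered secondary alcohol, and SN2 quaternisation at the primary carbon gives the Wittig salt without the acid that the doubly allylic C8–O bond would not tolerate.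

Step 9
Reactants: 15 {(2E)-3-[(2R,6S,7aR)-6-hydroxy-4,4,7a-trimethyl-2,4,5,6,7,7a-hexahydro-1-benzofuran-2-yl]but-2-en-1-yl}triphenylphosphonium bromide; 16 (2E,4E,6E)-2,7-dimethylocta-2,4,6-trienedial
Product: 17 (2E,4E,6E,8E,10E)-11-[(2R,6S,7aR)-6-hydroxy-4,4,7a-trimethyl-2,4,5,6,7,7a-hexahydro-1-benzofuran-2-yl]-2,7-dimethyldodeca-2,4,6,8,10-pentaenal
Conditions: 16 (3 equiv), NaOMe, MeOH/CH2Cl2, −10 °C to rt; then heptane, 80 °C
Reagents that add atoms: none
Why: Wittig olefination of the allylic ylide with one aldehyde group of the excess symmetrical dialdehyde forms C11=C12, the ylide being generated by a mild base in the presence of the aldehyde so that it is trapped before it can open the dihydrofuran, and any 11Z isomer, a hindered cis bond, should isomerise to E on warming.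

Step 10
Reactants: 17 (2E,4E,6E,8E,10E)-11-[(2R,6S,7aR)-6-hydroxy-4,4,7a-trimethyl-2,4,5,6,7,7a-hexahydro-1-benzofuran-2-yl]-2,7-dimethyldodeca-2,4,6,8,10-pentaenal
Product: 18 (2R,6S,7aR)-2-[(2E,4E,6E,8E,10E)-12-hydroxy-6,11-dimethyldodeca-2,4,6,8,10-pentaen-2-yl]-4,4,7a-trimethyl-2,4,5,6,7,7a-hexahydro-1-benzofuran-6-ol (CNP0239155.2)
Conditions: NaBH4, MeOH/THF, 0 °C
Reagents that add atoms: none
Why: Chemoselective 1,2-reduction of the polyenal to the primary allylic alcohol, which leaves the polyene and all stereocentres untouched.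

Compound list
1 | (tert-butyldimethylsilyloxy)acetaldehyde | O=CCO[Si](C)(C)C(C)(C)C | starting material
2 | 2-(triphenyl-λ5-phosphanylidene)propanal | CC(C=O)=P(c1ccccc1)(c1ccccc1)c1ccccc1 | starting material
3 | (2E)-4-[(tert-butyldimethylsilyl)oxy]-2-methylbut-2-enal | O=C/C(C)=C/CO[Si](C)(C)C(C)(C)C | intermediate
4 | 3-methoxy-3-methylbut-1-yne | C#CC(C)(C)OC | starting material
5 | (2E,4S)-1-[(tert-butyldimethylsilyl)oxy]-7-methoxy-3,7-dimethyloct-2-en-5-yn-4-ol | COC(C)(C)C#C[C@@H](O)/C(C)=C/CO[Si](C)(C)C(C)(C)C | intermediate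
6 | (2E,4R)-1-[(tert-butyldimethylsilyl)oxy]-3,7-dimethylocta-2,5,6-trien-4-ol | CC(C)=C=C[C@@H](O)/C(C)=C/CO[Si](C)(C)C(C)(C)C | intermediate
7 | pent-3-yn-2-one | CC#CC(C)=O | starting material
8 | (3E)-4-({(2E,4R)-1-[(tert-butyldimethylsilyl)oxy]-3,7-dimethylocta-2,5,6-trien-4-yl}oxy)pent-3-en-2-one | CC(=O)/C=C(\C)O[C@H](C=C=C(C)C)/C(C)=C/CO[Si](C)(C)C(C)(C)C | intermediate
9 | lithium (3E)-4-({(2E,4R)-1-[(tert-butyldimethylsilyl)oxy]-3,7-dimethylocta-2,5,6-trien-4-yl}oxy)penta-1,3-dien-2-olate | [Li]OC(=C)/C=C(\C)O[C@H](C=C=C(C)C)/C(C)=C/CO[Si](C)(C)C(C)(C)C | intermediate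
10 | tert-butyl{[(3E)-4-({(2E,4R)-1-[(tert-butyldimethylsilyl)oxy]-3,7-dimethylocta-2,5,6-trien-4-yl}oxy)penta-1,3-dien-2-yl]oxy}dimethylsilane | C=C(O[Si](C)(C)C(C)(C)C)/C=C(\C)O[C@H](C=C=C(C)C)/C(C)=C/CO[Si](C)(C)C(C)(C)C | intermediate
11 | tert-butyl({(2E)-3-[(2R,7aR)-6-{[tert-butyl(dimethyl)silyl]oxy}-4,4,7a-trimethyl-2,4,5,7a-tetrahydro-1-benzofuran-2-yl]but-2-en-1-yl}oxy)dimethylsilane | CC(C)(C)[Si](C)(C)OC/C=C(\C)[C@H]1C=C2C(C)(C)CC(O[Si](C)(C)C(C)(C)C)=C[C@@]2(C)O1 | intermediate
12 | (2R,7aR)-2-[(2E)-4-hydroxybut-2-en-2-yl]-4,4,7a-trimethyl-4,5,7,7a-tetrahydro-1-benzofuran-6(2H)-one | OC/C=C(\C)[C@H]1C=C2C(C)(C)CC(=O)C[C@@]2(C)O1 | intermediate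
13 | (2R,6S,7aR)-2-[(2E)-4-hydroxybut-2-en-2-yl]-4,4,7a-trimethyl-2,4,5,6,7,7a-hexahydro-1-benzofuran-6-ol | OC/C=C(\C)[C@H]1C=C2C(C)(C)C[C@H](O)C[C@@]2(C)O1 | intermediate
14 | (2R,6S,7aR)-2-[(2E)-4-bromobut-2-en-2-yl]-4,4,7a-trimethyl-2,4,5,6,7,7a-hexahydro-1-benzofuran-6-ol | BrC/C=C(\C)[C@H]1C=C2C(C)(C)C[C@H](O)C[C@@]2(C)O1 | intermediate
15 | {(2E)-3-[(2R,6S,7aR)-6-hydroxy-4,4,7a-trimethyl-2,4,5,6,7,7a-hexahydro-1-benzofuran-2-yl]but-2-en-1-yl}triphenylphosphonium bromide | [Br-].c1ccc(cc1)[P+](c1ccccc1)(c1ccccc1)C/C=C(\C)[C@H]1C=C2C(C)(C)C[C@H](O)C[C@@]2(C)O1 | intermediate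
16 | (2E,4E,6E)-2,7-dimethylocta-2,4,6-trienedial | O=C/C(C)=C/C=C/C=C(\C)C=O | starting material
17 | (2E,4E,6E,8E,10E)-11-[(2R,6S,7aR)-6-hydroxy-4,4,7a-trimethyl-2,4,5,6,7,7a-hexahydro-1-benzofuran-2-yl]-2,7-dimethyldodeca-2,4,6,8,10-pentaenal | CC(/C=C/C=C(\C)[C@H]1C=C2C(C)(C)C[C@H](O)C[C@@]2(C)O1)=C\C=C\C=C(/C)C=O | intermediate
18 | (2R,6S,7aR)-2-[(2E,4E,6E,8E,10E)-12-hydroxy-6,11-dimethyldodeca-2,4,6,8,10-pentaen-2-yl]-4,4,7a-trimethyl-2,4,5,6,7,7a-hexahydro-1-benzofuran-6-ol | CC(/C=C/C=C(\C)[C@H]1C=C2C(C)(C)C[C@H](O)C[C@@]2(C)O1)=C\C=C\C=C(/C)CO | target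

Total step count: 10. Longest linear sequence: 10 steps (1 to 18).

Steps most likely to fail

1. Step 5. The allyl vinyl ether array of 10 (C4=C5–O–C8 with either the allene or the C9=C10 alkene) may undergo a [3,3] shift faster than the cycloaddition. Facial discrimination at C5 by the remote C8 centre may also be low, and a 1,5-hydrogen shift from the inside methyl group may erode the diene.

2. Step 9. The ylide may open the dihydrofuran by 1,4-elimination of the C8–O bond before it meets the aldehyde, both aldehyde groups of 16 may react, and the new C11=C12 bond may form as an E/Z mixture.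
Fallback from 13 and 16, back at 18: the polarity of the coupling is reversed so that the ylide sits on the chain fragment.
- MnO2 in CH2Cl2 oxidises only the allylic alcohol of 13 to (2E)-3-[(2R,6S,7aR)-6-hydroxy-4,4,7a-trimethyl-2,4,5,6,7,7a-hexahydro-1-benzofuran-2-yl]but-2-enal F1.
- NaBH4 reduces 16 to (2E,4E,6E)-2,7-dimethylocta-2,4,6-triene-1,8-diol F2.
- One equivalent of PPh3·HBr in MeOH converts F2 into [(2E,4E,6E)-8-hydroxy-2,7-dimethylocta-2,4,6-trien-1-yl]triphenylphosphonium bromide F3.
- Wittig reaction of F3 with F1 (NaOMe, MeOH/CH2Cl2) forms C11=C12 and gives 18 directly.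

3. Step 4. The phosphine may isomerise ynone 7 to the allenone and divert the alcohol to γ-addition or oligomers, and the hindered secondary alcohol may add slowly.
Fallback from 6, back at 8: conjugate addition to an alkyne is replaced by addition–elimination on a β-chloro enone.
- Acetylacetone with oxalyl chloride and catalytic DMF gives (3E)-4-chloropent-3-en-2-one F4.
- The sodium alkoxide of 6 (NaH, THF, 0 °C) displaces chloride from F4 and should give 8 as the favoured E isomer.

Further compounds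
F1 | step 9 | (2E)-3-[(2R,6S,7aR)-6-hydroxy-4,4,7a-trimethyl-2,4,5,6,7,7a-hexahydro-1-benzofuran-2-yl]but-2-enal | O=C/C=C(\C)[C@H]1C=C2C(C)(C)C[C@H](O)C[C@@]2(C)O1
F2 | step 9 | (2E,4E,6E)-2,7-dimethylocta-2,4,6-triene-1,8-diol | OC/C(C)=C/C=C/C=C(\C)CO
F3 | step 9 | [(2E,4E,6E)-8-hydroxy-2,7-dimethylocta-2,4,6-trien-1-yl]triphenylphosphonium bromide | [Br-].OC/C(C)=C/C=C/C=C(\C)C[P+](c1ccccc1)(c1ccccc1)c1ccccc1
F4 | step 4 | (3E)-4-chloropent-3-en-2-one | CC(=O)/C=C(\C)Cl
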